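The unit I count in is one hour of free catalyst at the concentration of the winter run.

| flask | substrate | reagent | capture agent | free catalyst | remark | time |
|---|---|---|---|---|---|---|
| noon | 0.010 M | 2 equiv | 1 mM | 0.11 mol% | run made earlier |  |
| winter | 0.010 M | 2 equiv | 1 mM | 0.48 mol% | run made earlier |  |
| Sunday's | 0.010 M | 2.00 equiv | 1.00 mM | 0.4 mol% |  | 20 h |
| Monday's | 0.010 M | 2.00 equiv | 1.00 mM | 0.2 mol% |  | 20 h |
| Friday's | 0.010 M | 2.00 equiv | 1.00 mM | 0.1 mol% |  | 20 h |

| run | time / h | open intermediate / % | trapped intermediate / % | product / % | substrate / % |
|---|---|---|---|---|---|
| noon | 2.00 | 65 | 4 | 11 | 22 |
| noon | 4.00 | 58 | 4 | 23 | 8 |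
| noon | 6.00 | 55 | 7 | 37 | 1 |
| noon | 8.00 | 44 | 9 | 48 | 0 |
| noon | 10.0 | 35 | 6 | 56 | 0 |
| winter | 2.00 | 43 | 0 | 53 | 0 |
| winter | 4.00 | 18 | 3 | 79 | 1 |
| winter | 6.00 | 7 | 6 | 88 | 2 |
| winter | 8.00 | 3 | 3 | 98 | 0 |
| winter | 10.0 | 1 | 6 | 93 | 0 |

(each reading ± 1.5 percentage points)



1. which of these there is most of at the end, counted by the substrate in it, Sunday's (product / open intermediate / trapped intermediate / substrate)
2. which of these there is most of at the end, counted by the substrate in it, Monday's (product / open intermediate / trapped intermediate / substrate)
3. which of these there is most of at the end, counted by the substrate in it, Friday's (product / open intermediate / trapped intermediate / substrate)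
4. amount of the one of these that there is most of at the end, in percent of the substrate charged, Sunday's
5. amount of the one of these that there is most of at the end, in percent of the substrate charged, Monday's
6. amount of the one of these that there is most of at the end, in percent of the substrate charged, Friday's

Does substrate matter at the end? In the noon run, at 0.11 mol% of free catalyst, substrate is down to 1% by 6.00 h, so for the end I follow open intermediate.

How fast does open intermediate clear? In the winter run it falls from 43% at 2.00 h to 3% at 8.00 h, and I treat this as pseudo-first-order. That reads as a clearing rate of 0.444 /h, the fall in the logarithm of open intermediate per unit of mine. For a flask with the substrate, reagent and capture agent charges of these runs, the clearing number is this rate times its hours times its catalyst concentration over the winter run's, and my estimate of the share still open is e to the minus that number.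

The noon run tests it: its number at 10.0 h is 1.02, which leaves 36.1%, and the reading is 35%. At 20 h the numbers are 7.40 for Sunday's flask, 3.70 for Monday's and 1.85 for Friday's, so I estimate 0.0614%, 2.48% and 15.7% open.

How much can the capture agent take? Its charge is 10.0% of the substrate, and I take that as the room for trapped intermediate. With that room filled, my estimates for product are 89.9%, 87.5% and 74.3%, so I expect product to lead in each of the three flasks.

The forecast says product for all three, at 94%, 90% and 76%, above my estimates, reasoning “about first order in catalyst”.

The flasks give product in all three, at 94.7%, 90.8% and 77.4%.

    substrate + free catalyst → free catalyst + open intermediate (k = 1200 /M/min)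
    free catalyst + open intermediate ⇌ catalyst intermediate (K = 116 /M, k = 249 /M/min)
    reagent + catalyst intermediate → free catalyst + product (k = 436 /M/min)
    open intermediate + capture agent → trapped intermediate (k = 0.530 /M/min)

My clearing number left 15.7% open in Friday's flask, which holds 13.5%. In Sunday's flask the turning of open intermediate with capture agent is the main reason that product stands at 94.7%, since that run without the step gives >99.9%. Take Monday's recipe at 0.0025 M of substrate, with capture agent unchanged, which goes beyond the charges my number holds: catalyst and reagent are each a quarter as concentrated, the number, which takes in the catalyst, is 0.925, and my estimate of what stays open is 39.7%. That neighbouring flask holds most as open intermediate, at 41.1%, against product at 35.7%.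

The runs come from a simulation on assumed constants; noise was put on by code.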